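**Plan**
Locants: oxolane O1, C2 (aryl), C3 (CH3), C4 (carbinol side chain), C5 (CH2). The retrosynthesis cuts, in order: O–Si; the C2–aryl bond together with C3–H; C3–CH3; the lactone O1–C2 bond; the C4–C(carbinol) bond.
Enabling feature: C2 is benzylic and bonded to ring oxygen O1, and C3 carries one H beside its methyl. O1–C2=C3 can therefore be drawn back to the flat enol ether of a 2,3-dihydrofuran, whose C-protonation gives the C2 oxocarbenium ion.
Forward: an anti-aldol reaction of a succinate imide with veratraldehyde joins the chain; lactonisation closes the oxolane ring (O1–C2); methylation, reduction and dehydration give the 4-methyl-2,3-dihydrofuran; HCl and then an aryl Grignard reagent add H and aryl across C2=C3 and join the two halves.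
Stereochemistry: C4 and the carbinol carbon come from the (R)-4-benzyloxazolidinone in the Mg-catalysed anti-aldol reaction. C3 and C2 are both set in the key step under control of C4: H and aryl enter the ring face opposite the C4 side chain (3,4-cis, 2,3-trans).

Key step: step 8

Remark on the chemistry: the C3 configuration of 12–14 is erased in step 7, so the epimer ratio of the methylation does not matter; 16 is taken as the purchasable THF solution.

Step 1
Reactants: 1 4-tert-butoxy-4-oxobutanoic acid; 2 (4R)-4-benzyl-1,3-oxazolidin-2-one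
Product: 4 tert-butyl 4-[(4R)-4-benzyl-2-oxo-1,3-oxazolidin-3-yl]-4-oxobutanoate, via mixed pivalic anhydride 3 (not isolated)
Conditions: PivCl, Et3N, THF, −20 °C; then LiCl, 2, −20 °C → rt
Reagents that add atoms: none
Why: N-acylation of the oxazolidinone through the mixed pivalic anhydride (LiCl-promoted) is the standard way to attach an Evans auxiliary, leaves the tert-butyl ester untouched and forms no stereocentre.

Step 2
Reactants: 4 tert-butyl 4-[(4R)-4-benzyl-2-oxo-1,3-oxazolidin-3-yl]-4-oxobutanoate; 5 3,4-dimethoxybenzaldehyde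
Product: 7 tert-butyl (3S,4R)-3-{[(4R)-4-benzyl-2-oxo-1,3-oxazolidin-3-yl]carbonyl}-4-(3,4-dimethoxyphenyl)-4-hydroxybutanoate, via trimethylsilyl ether 6 (not isolated)
Conditions: MgCl2 (0.2 equiv), Et3N, TMSCl, EtOAc, rt; then MeOH, TFA (cat.), rt
Reagents that add atoms: none
Why: The MgCl2-catalysed, silyl-chloride-driven Evans anti-aldol reaction of N-acyloxazolidinones with non-enolisable aromatic aldehydes runs through the Mg-chelated Z-enolate, the aldehyde adding to the enolate face opposite the benzyl group in a boat-like transition state, which should set the α-carbon as S and the carbinol carbon as R (anti) with the (R)-auxiliary.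

Step 3
Reactants: 7 tert-butyl (3S,4R)-3-{[(4R)-4-benzyl-2-oxo-1,3-oxazolidin-3-yl]carbonyl}-4-(3,4-dimethoxyphenyl)-4-hydroxybutanoate
Product: 8 tert-butyl (3S,4R)-3-{[(4R)-4-benzyl-2-oxo-1,3-oxazolidin-3-yl]carbonyl}-4-[(tert-butyldimethylsilyl)oxy]-4-(3,4-dimethoxyphenyl)butanoate
Conditions: TBSOTf, 2,6-lutidine, CH2Cl2, −78 → 0 °C
Reagents that add atoms: tert-butyldimethylsilyl trifluoromethanesulfonate, CC(C)(C)[Si](C)(C)OS(=O)(=O)C(F)(F)F
Why: Silylation of a hindered aldol hydroxyl with a silyl triflate and 2,6-lutidine is routine, creates no stereocentre and blocks retro-aldol cleavage and lactonisation onto the tert-butyl ester.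

Step 4
Reactants: 8 tert-butyl (3S,4R)-3-{[(4R)-4-benzyl-2-oxo-1,3-oxazolidin-3-yl]carbonyl}-4-[(tert-butyldimethylsilyl)oxy]-4-(3,4-dimethoxyphenyl)butanoate
Product: 10 (4R)-4-{(R)-[(tert-butyldimethylsilyl)oxy](3,4-dimethoxyphenyl)methyl}oxolan-2-one, via hydroxy tert-butyl ester 9 (not isolated)
Conditions: LiBH4, MeOH (1 equiv), THF, 0 °C; then PPTS (cat.), PhMe, 70 °C
Reagents that add atoms: none
Why: LiBH4 cleaves the N-acyloxazolidinone reductively to the primary alcohol much faster than it attacks a tert-butyl ester (reductive auxiliary removal), and the γ-hydroxy ester then closes to the γ-lactone by acid-catalysed 5-exo-trig transesterification without touching a stereocentre.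

Step 5
Reactants: 10 (4R)-4-{(R)-[(tert-butyldimethylsilyl)oxy](3,4-dimethoxyphenyl)methyl}oxolan-2-one
Product: 12 (3R,4R)-4-{(R)-[(tert-butyldimethylsilyl)oxy](3,4-dimethoxyphenyl)methyl}-3-methyloxolan-2-one (3,4-trans lactone), via lithium enolate 11 (not isolated)
Conditions: LDA, THF, −78 °C; then MeI, −78 → −40 °C
Reagents that add atoms: iodomethane, CI
Why: Enolate alkylation of the γ-butyrolactone with iodomethane should occur anti to the bulky C4 substituent to give mainly the 3,4-trans lactone, and the C3 configuration is immaterial because C3 becomes sp2 in step 7.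

Step 6
Reactants: 12 (3R,4R)-4-{(R)-[(tert-butyldimethylsilyl)oxy](3,4-dimethoxyphenyl)methyl}-3-methyloxolan-2-one
Product: 13 (3R,4R)-4-{(R)-[(tert-butyldimethylsilyl)oxy](3,4-dimethoxyphenyl)methyl}-3-methyloxolan-2-ol (anomer mixture)
Conditions: DIBAL-H, CH2Cl2, −78 °C; Rochelle salt work-up
Reagents that add atoms: none
Why: Partial lactone reduction with DIBAL-H at −78 °C stops at the lactol because the aluminium hemiacetal is stable until work-up, and the anomeric mixture is of no consequence.

Step 7
Reactants: 13 (3R,4R)-4-{(R)-[(tert-butyldimethylsilyl)oxy](3,4-dimethoxyphenyl)methyl}-3-methyloxolan-2-ol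
Product: 15 tert-butyl{(R)-(3,4-dimethoxyphenyl)[(3R)-4-methyl-2,3-dihydrofuran-3-yl]methoxy}dimethylsilane, via anomeric mesylate 14 (not isolated)
Conditions: MsCl, Et3N (excess), CH2Cl2, −40 °C → reflux
Reagents that add atoms: none
Why: Sulfonylation of the lactol hydroxyl followed by amine-mediated loss of methanesulfonic acid through the oxocarbenium ion (lactol dehydration to a furanoid glycal) should give a single enol ether, because C3–H is the only β-hydrogen.

Step 8
Reactants: 15 tert-butyl{(R)-(3,4-dimethoxyphenyl)[(3R)-4-methyl-2,3-dihydrofuran-3-yl]methoxy}dimethylsilane; 16 (3,4-dimethoxyphenyl)magnesium bromide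
Product: 18 tert-butyl{(R)-(3,4-dimethoxyphenyl)[(3R,4S,5S)-5-(3,4-dimethoxyphenyl)-4-methyloxolan-3-yl]methoxy}dimethylsilane, via chloro ether 17 (not isolated)
Conditions: HCl (1.05 equiv, 2 M in Et2O), CH2Cl2, −78 °C; then 16 (2.5 equiv, THF), −78 → −20 °C
Reagents that add atoms: none
Why: Dry HCl C-protonates the enol ether at C3 to the C2 oxocarbenium ion, which chloride captures at once as the α-chloro ether 17, and the aryl Grignard reagent then replaces chloride at C2 through the same oxocarbenium ion pair, so that H and aryl add across C2=C3 in one flask. The closest known reaction type is the classical hydrochlorination of dihydropyran or dihydrofuran followed by Grignard substitution of the 2-chloro ether, together with aryl-metal additions to five-membered cyclic oxocarbenium ions. No ring is closed in this step. C3 is set by protonation on the ring face opposite the bulky C4 CH(OTBS)Ar group, which allylic strain with the C3 methyl should push into a pseudoaxial position, so the methyl ends cis to the C4 substituent; C2 is set by aryl delivery anti to both the C3 methyl and the C4 side chain (inside attack on the envelope with the C4 group pseudoequatorial), which should give the 2,3-trans ether. The step needs kinetic face selectivity in the protonation and substitution in preference to loss of HCl back to 15; the first is secured by irreversible chloride capture at −78 °C, the second by magnesium-assisted ionisation of the α-chloro ether and its fast capture by the aryl nucleophile. The benzylic silyl ether and the aryl methyl ethers should be inert to one equivalent of HCl at −78 °C and to the Grignard reagent.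

Step 9
Reactants: 18 tert-butyl{(R)-(3,4-dimethoxyphenyl)[(3R,4S,5S)-5-(3,4-dimethoxyphenyl)-4-methyloxolan-3-yl]methoxy}dimethylsilane
Product: 19 (R)-(3,4-dimethoxyphenyl)[(3R,4S,5S)-5-(3,4-dimethoxyphenyl)-4-methyloxolan-3-yl]methanol
Conditions: TBAF, THF, 0 °C → rt
Reagents that add atoms: none
Why: Fluoride-mediated desilylation is selective for the silyl ether and touches none of the four stereocentres.

**Compound list**
1 | 4-tert-butoxy-4-oxobutanoic acid (mono-tert-butyl succinate) | CC(C)(C)OC(=O)CCC(=O)O | starting material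
2 | (4R)-4-benzyl-1,3-oxazolidin-2-one | O=C1N[C@H](Cc2ccccc2)CO1 | starting material
3 | 4-tert-butoxy-4-oxobutanoic 2,2-dimethylpropanoic anhydride | CC(C)(C)OC(=O)CCC(=O)OC(=O)C(C)(C)C | intermediate
4 | tert-butyl 4-[(4R)-4-benzyl-2-oxo-1,3-oxazolidin-3-yl]-4-oxobutanoate | CC(C)(C)OC(=O)CCC(=O)N1[C@H](Cc2ccccc2)COC1=O | intermediate
5 | 3,4-dimethoxybenzaldehyde (veratraldehyde) | COc1ccc(C=O)cc1OC | starting material
6 | tert-butyl (3S,4R)-3-{[(4R)-4-benzyl-2-oxo-1,3-oxazolidin-3-yl]carbonyl}-4-(3,4-dimethoxyphenyl)-4-(trimethylsilyloxy)butanoate | O=C([C@H]([C@@H](O[Si](C)(C)C)c1ccc(OC)c(OC)c1)CC(=O)OC(C)(C)C)N1[C@H](Cc2ccccc2)COC1=O | intermediate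
7 | tert-butyl (3S,4R)-3-{[(4R)-4-benzyl-2-oxo-1,3-oxazolidin-3-yl]carbonyl}-4-(3,4-dimethoxyphenyl)-4-hydroxybutanoate | O=C([C@H]([C@@H](O)c1ccc(OC)c(OC)c1)CC(=O)OC(C)(C)C)N1[C@H](Cc2ccccc2)COC1=O | intermediate
8 | tert-butyl (3S,4R)-3-{[(4R)-4-benzyl-2-oxo-1,3-oxazolidin-3-yl]carbonyl}-4-[(tert-butyldimethylsilyl)oxy]-4-(3,4-dimethoxyphenyl)butanoate | O=C([C@H]([C@@H](O[Si](C)(C)C(C)(C)C)c1ccc(OC)c(OC)c1)CC(=O)OC(C)(C)C)N1[C@H](Cc2ccccc2)COC1=O | intermediate
9 | tert-butyl (3R,4R)-4-[(tert-butyldimethylsilyl)oxy]-4-(3,4-dimethoxyphenyl)-3-(hydroxymethyl)butanoate | OC[C@H]([C@@H](O[Si](C)(C)C(C)(C)C)c1ccc(OC)c(OC)c1)CC(=O)OC(C)(C)C | intermediate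
10 | (4R)-4-{(R)-[(tert-butyldimethylsilyl)oxy](3,4-dimethoxyphenyl)methyl}oxolan-2-one | O1C[C@H]([C@@H](O[Si](C)(C)C(C)(C)C)c2ccc(OC)c(OC)c2)CC1=O | intermediate
11 | lithium enolate of 10 | O1C[C@H]([C@@H](O[Si](C)(C)C(C)(C)C)c2ccc(OC)c(OC)c2)C=C1[O-].[Li+] | intermediate
12 | (3R,4R)-4-{(R)-[(tert-butyldimethylsilyl)oxy](3,4-dimethoxyphenyl)methyl}-3-methyloxolan-2-one (3,4-trans) | O1C[C@H]([C@@H](O[Si](C)(C)C(C)(C)C)c2ccc(OC)c(OC)c2)[C@@H](C)C1=O | intermediate
13 | (3R,4R)-4-{(R)-[(tert-butyldimethylsilyl)oxy](3,4-dimethoxyphenyl)methyl}-3-methyloxolan-2-ol (anomer mixture) | O1C[C@H]([C@@H](O[Si](C)(C)C(C)(C)C)c2ccc(OC)c(OC)c2)[C@@H](C)C1O | intermediate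
14 | (3R,4R)-4-{(R)-[(tert-butyldimethylsilyl)oxy](3,4-dimethoxyphenyl)methyl}-3-methyloxolan-2-yl methanesulfonate | O1C[C@H]([C@@H](O[Si](C)(C)C(C)(C)C)c2ccc(OC)c(OC)c2)[C@@H](C)C1OS(C)(=O)=O | intermediate
15 | tert-butyl{(R)-(3,4-dimethoxyphenyl)[(3R)-4-methyl-2,3-dihydrofuran-3-yl]methoxy}dimethylsilane | O1C[C@H]([C@@H](O[Si](C)(C)C(C)(C)C)c2ccc(OC)c(OC)c2)C(C)=C1 | intermediate
16 | (3,4-dimethoxyphenyl)magnesium bromide | COc1ccc([Mg]Br)cc1OC | starting material
17 | tert-butyl{(R)-[(3R,4S)-5-chloro-4-methyloxolan-3-yl](3,4-dimethoxyphenyl)methoxy}dimethylsilane (C5 epimers) | ClC1OC[C@H]([C@@H](O[Si](C)(C)C(C)(C)C)c2ccc(OC)c(OC)c2)[C@@H]1C | intermediate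
18 | tert-butyl{(R)-(3,4-dimethoxyphenyl)[(3R,4S,5S)-5-(3,4-dimethoxyphenyl)-4-methyloxolan-3-yl]methoxy}dimethylsilane | COc1ccc([C@H]2OC[C@H]([C@@H](O[Si](C)(C)C(C)(C)C)c3ccc(OC)c(OC)c3)[C@@H]2C)cc1OC | intermediate
19 | (R)-(3,4-dimethoxyphenyl)[(3R,4S,5S)-5-(3,4-dimethoxyphenyl)-4-methyloxolan-3-yl]methanol | COc1ccc([C@H]2OC[C@H]([C@@H](O)c3ccc(OC)c(OC)c3)[C@@H]2C)cc1OC | target

**Step count and risks**
Total step count: 9. Longest linear sequence: 9 steps (1 → 19).

Step 8. What may go wrong is insufficient face selectivity in the C-protonation, which would carry the C3 epimer on to the all-trans ether, and loss of HCl from 17 back to 15 when the basic Grignard reagent is added. The fallback sets out from 12 and returns at 17, and through it at 18. It fixes C3 on the lactone before the fragments are joined, where the epimers can be separated and the unwanted one recycled. Lactone 12 is deprotonated again (LDA, THF, −78 °C) and the enolate 11 is quenched at −78 °C with the hindered proton donor 2,6-di-tert-butyl-4-methylphenol, which should protonate C3 anti to the C4 substituent and give mainly (3S,4R)-4-{(R)-[(tert-butyldimethylsilyl)oxy](3,4-dimethoxyphenyl)methyl}-3-methyloxolan-2-one F1 (3,4-cis lactone). DIBAL-H reduction with acetylation of the aluminium hemiacetal in the same flask (Ac2O, pyridine, DMAP) should give (3S,4R)-4-{(R)-[(tert-butyldimethylsilyl)oxy](3,4-dimethoxyphenyl)methyl}-3-methyloxolan-2-yl acetate F2. Dry HCl in Et2O at 0 °C exchanges acetate for chloride to give 17, which is treated with 16 as in step 8 to reach 18.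

Step 2. What may go wrong is slow soft enolisation or retro-aldol cleavage with the electron-rich aldehyde, erosion of the anti selectivity, and lactonisation of the free hydroxyl onto the tert-butyl ester after desilylation. The fallback sets out from 4 and returns at 7; it creates the carbinol centre by reduction, not by C–C bond formation. The lithium enolate of 4 (LDA, THF, −78 °C) is C-acylated with 3,4-dimethoxybenzoyl chloride on the face opposite the benzyl group to give tert-butyl (3S)-3-{[(4R)-4-benzyl-2-oxo-1,3-oxazolidin-3-yl]carbonyl}-4-(3,4-dimethoxyphenyl)-4-oxobutanoate F3, whose α-centre is held against epimerisation by allylic strain. Corey–Bakshi–Shibata reduction with Me-CBS, used as whichever enantiomer gives the (3S,4R) product, and catecholborane (toluene, −78 °C, aryl as the large group) should then deliver the (R)-carbinol 7 under reagent control.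

Step 7. What may go wrong is incomplete elimination, with return of the lactol on work-up by hydrolysis of the anomeric sulfonate or chloride, and acid-catalysed hydration or oligomerisation of the enol ether during isolation. The fallback sets out from 13 and returns at 15; it replaces the transient sulfonate by an isolable ester that is ionised under buffered, anhydrous conditions. The lactol is acetylated (Ac2O, Et3N, DMAP, CH2Cl2) to (3R,4R)-4-{(R)-[(tert-butyldimethylsilyl)oxy](3,4-dimethoxyphenyl)methyl}-3-methyloxolan-2-yl acetate F4. The purified acetate is treated with TMSOTf and iPr2NEt (CH2Cl2, −20 → 0 °C), so that the oxocarbenium ion is deprotonated at C3 by the hindered amine to give 15.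

Further compounds
F1 | step 8 | (3S,4R)-4-{(R)-[(tert-butyldimethylsilyl)oxy](3,4-dimethoxyphenyl)methyl}-3-methyloxolan-2-one (3,4-cis) | O1C[C@H]([C@@H](O[Si](C)(C)C(C)(C)C)c2ccc(OC)c(OC)c2)[C@H](C)C1=O
F2 | step 8 | (3S,4R)-4-{(R)-[(tert-butyldimethylsilyl)oxy](3,4-dimethoxyphenyl)methyl}-3-methyloxolan-2-yl acetate (anomer mixture) | CC(=O)OC1OC[C@H]([C@@H](O[Si](C)(C)C(C)(C)C)c2ccc(OC)c(OC)c2)[C@@H]1C
F3 | step 2 | tert-butyl (3S)-3-{[(4R)-4-benzyl-2-oxo-1,3-oxazolidin-3-yl]carbonyl}-4-(3,4-dimethoxyphenyl)-4-oxobutanoate | O=C([C@H](C(=O)c1ccc(OC)c(OC)c1)CC(=O)OC(C)(C)C)N1[C@H](Cc2ccccc2)COC1=O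
F4 | step 7 | (3R,4R)-4-{(R)-[(tert-butyldimethylsilyl)oxy](3,4-dimethoxyphenyl)methyl}-3-methyloxolan-2-yl acetate (anomer mixture) | CC(=O)OC1OC[C@H]([C@@H](O[Si](C)(C)C(C)(C)C)c2ccc(OC)c(OC)c2)[C@H]1C
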